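**Strategy**

Ring A is disconnected at C2–C3 and C1–C10: a two-carbon unit (C1–C2, phenyl vinyl sulfone) is inserted between the methyl-bearing C10 and the carbinol C3, exploiting their 1,4-disposition across ring A next to the gem-dimethyl C4. The precursor is a monocyclic ring B epoxy aldehyde. Trivalent titanium opens the C9–C10 epoxide to a tertiary C10 radical that adds to the sulfone; the C2 centre then closes onto the neopentyl aldehyde. One operation builds ring A, the quaternary C10 and the 3β-carbinol under control of C5 (CBS reduction, then Claisen chirality transfer), and keeps a C9 oxygen that later delivers the exocyclic methylene and the homofarnesyl chain.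

Key step: step 4

Remark: terpenoid numbering is used for the bicyclic compounds (ring A: C1–C5 and C10; ring B: C5–C10; C4 bears the geminal methyls, C10 the angular methyl, C11 is the first side-chain carbon, C26 the exocyclic methylene carbon; α is the face of the C5 hydrogen, β that of the C10 methyl), and 1-iodo-2-methylprop-1-ene and (2E,6E)-farnesyl bromide are taken as purchasable.

**Route**

Step 1
Reactants: 1 2-methylcyclohex-2-en-1-one
Product: 2 (S)-2-methylcyclohex-2-en-1-ol
Conditions: (R)-2-methyl-CBS-oxazaborolidine (10 mol%), BH3·SMe2, THF, −20 °C; MeOH quench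
Reagents that add atoms: none
Why: Corey–Bakshi–Shibata reduction, in which the carbonyl binds with the larger α-methylvinyl arm away from the catalyst, so the (R)-catalyst should deliver hydride to the face that gives the (S)-allylic alcohol, the only stereocenter of the route set by a catalyst.

Step 2
Reactants: 2 (S)-2-methylcyclohex-2-en-1-ol; 3 1-iodo-2-methylprop-1-ene
Product: 5 (R)-2-methyl-2-(2-methylcyclohex-2-en-1-yl)propanal, via allyl vinyl ether 4 (not isolated)
Conditions: CuI (10 mol%), 3,4,7,8-tetramethyl-1,10-phenanthroline (20 mol%), Cs2CO3, o-xylene, 120 °C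
Reagents that add atoms: none
Why: Domino Ullmann-type copper-catalysed O-vinylation and Claisen rearrangement, in which the suprafacial [3,3] shift forms the C5–C4 bond on the ring face that the C–O bond leaves, so the carbinol configuration is transferred to C5 ((S) to (R)), the quaternary C4 with its aldehyde is created and the alkene moves to C9=C10.

Step 3
Reactants: 5 (R)-2-methyl-2-(2-methylcyclohex-2-en-1-yl)propanal
Product: 6 2-methyl-2-[(1S,2S,6R)-1-methyl-7-oxabicyclo[4.1.0]heptan-2-yl]propanal (9α,10α-epoxide, trans to the C5 arm)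
Conditions: mCPBA (1.05 equiv), NaHCO3, CH2Cl2, 0 °C
Reagents that add atoms: mCPBA, O=C(OO)c1cccc(Cl)c1
Why: Prilezhaev epoxidation, in which the electron-rich trisubstituted alkene should react much faster than the hindered aldehyde undergoes Baeyer–Villiger oxidation and the peracid approaches anti to the pseudoaxial CMe2CHO arm (the C9 configuration is erased later).

Step 4
Reactants: 6 2-methyl-2-[(1S,2S,6R)-1-methyl-7-oxabicyclo[4.1.0]heptan-2-yl]propanal; 7 phenyl vinyl sulfone
Product: 10 2α-phenylsulfonyl-4,4,10-trimethyl-trans-decalin-3β,9α-diol, via C10 tertiary radical 8 (not isolated), via C2 sulfonyl radical 9 (not isolated)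
Conditions: Cp2TiCl2 (titanocene dichloride, 2.5 equiv), Mn dust, THF, rt (forms Cp2TiCl, trivalent titanium); added slowly to 6 and 7 (4 equiv), THF, rt; then 1 M HCl
Reagents that add atoms: none
Why: Proposed new method: Cp2TiCl opens the trisubstituted epoxide by single-electron transfer to the tertiary C10 radical carrying a C9 titanium alkoxide, this radical adds to phenyl vinyl sulfone (C1–C10), and the C2 α-sulfonyl radical is reduced by a second Cp2TiCl to a titanium-bound sulfonyl carbanion that adds to the aldehyde (C2–C3). The closest known reaction types are the titanocene-mediated reductive epoxide opening with Giese addition to acrylic acceptors, additions of titanated sulfones to aldehydes, and hydrogen-atom-transfer Giese–aldol annulations of unsaturated aldehydes; joining them in one flask is the new element. Ring A closes in the 6-exo-trig mode onto the carbonyl carbon through a chair transition state. C10 is controlled by C5, because the bulky CMe2CHO arm sits pseudoaxial next to the planar radical and the acceptor enters anti to it, which gives the trans ring fusion with the methyl β; C3 should form with the titanium-bound oxygen equatorial (3β), and a catalytic-base retro-aldol/aldol equilibration of the β-hydroxy sulfone can correct a C3 epimer; C2 is removed in step 5. The step needs the epoxide to be reduced faster than the aldehyde and the tertiary radical to be trapped by the sulfone faster than by Cp2TiCl (β-hydride elimination), which the low pinacol reactivity of a neopentyl aliphatic aldehyde and the slow addition of the titanium reagent to excess acceptor should secure.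

Step 5
Reactants: 10 2α-phenylsulfonyl-4,4,10-trimethyl-trans-decalin-3β,9α-diol
Product: 11 4,4,10-trimethyl-trans-decalin-3β,9α-diol
Conditions: sodium amalgam Na(Hg) (6%), Na2HPO4, MeOH/THF, −20 °C
Reagents that add atoms: none
Why: Reductive desulfonylation by electron transfer cleaves the secondary C2–S bond; buffer and low temperature should suppress retro-aldol opening, and the free β-hydroxyl is too poor a leaving group for Julia-type elimination, so C3 is untouched.

Step 6
Reactants: 11 4,4,10-trimethyl-trans-decalin-3β,9α-diol
Product: 12 3β-(tert-butyldimethylsilyloxy)-4,4,10-trimethyl-trans-decalin-9α-ol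
Conditions: TBSCl (1.2 equiv), imidazole, DMF, rt
Reagents that add atoms: TBSCl, CC(C)(C)[Si](C)(C)Cl
Why: Sterically controlled silyl ether formation, in which the equatorial 3β-hydroxyl should react in preference to the axial 9α-hydroxyl that is flanked by the quaternary C10 and by 1,3-diaxial hydrogens at C5 and C7.

Step 7
Reactants: 12 3β-(tert-butyldimethylsilyloxy)-4,4,10-trimethyl-trans-decalin-9α-ol
Product: 13 3β-(tert-butyldimethylsilyloxy)-4,4,10-trimethyl-trans-decalin-9-one
Conditions: Dess–Martin periodinane, CH2Cl2, rt
Reagents that add atoms: none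
Why: Dess–Martin oxidation converts the remaining hindered axial carbinol into the C9 ketone under neutral conditions that leave the silyl ether and C3 untouched.

Step 8
Reactants: 13 3β-(tert-butyldimethylsilyloxy)-4,4,10-trimethyl-trans-decalin-9-one
Product: 14 3β-(tert-butyldimethylsilyloxy)-4,4,10-trimethyl-8-methylene-trans-decalin-9-one
Conditions: paraformaldehyde, N-methylanilinium trifluoroacetate, THF, reflux
Reagents that add atoms: paraformaldehyde (formaldehyde), C=O
Why: Mannich-type α-methylenation (iminium addition to the enol, then β-elimination of the amine) is regiospecific because C10 is quaternary and the ketone can enolise only toward C8, which installs C26.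

Step 9
Reactants: 15 thioanisole; 16 (2E,6E)-farnesyl bromide
Product: 18 (3E,7E)-homofarnesyl phenyl sulfide, via phenylthiomethyllithium 17 (not isolated)
Conditions: n-BuLi, DABCO, THF, 0 °C; then 16, −78 °C to rt
Reagents that add atoms: none
Why: SN2 alkylation of the sulfur-stabilised carbanion of thioanisole at the primary allylic bromide adds the one missing carbon (C11) without touching the E,E-trisubstituted alkenes.

Step 10
Reactants: 18 (3E,7E)-homofarnesyl phenyl sulfide; 14 3β-(tert-butyldimethylsilyloxy)-4,4,10-trimethyl-8-methylene-trans-decalin-9-one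
Product: 21 3β-(tert-butyldimethylsilyloxy)-9α-homofarnesyl-4,4,10-trimethyl-8-methylene-trans-decalin-9β-yl methyl carbonate, via homofarnesyllithium 19 (not isolated), via C9 lithium alkoxide 20 (not isolated)
Conditions: lithium 4,4′-di-tert-butylbiphenylide (LiDBB, 2.2 equiv), THF, −78 °C; CeCl3, −78 °C; then 14; then ClCO2Me (excess), −78 to 0 °C
Reagents that add atoms: methyl chloroformate, COC(=O)Cl
Why: Reductive lithiation of the alkyl phenyl sulfide by the arene radical anion gives the primary organolithium, whose organocerium form adds 1,2 to the non-enolisable cross-conjugated ketone (expected from the α face, anti to the axial C10 methyl), and the hindered alkoxide is acylated in the flask; the new C9 configuration does not matter because C9 becomes part of a π-allyl in step 11.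

Step 11
Reactants: 21 3β-(tert-butyldimethylsilyloxy)-9α-homofarnesyl-4,4,10-trimethyl-8-methylene-trans-decalin-9β-yl methyl carbonate
Product: 22 tert-butyldimethylsilyl ether of the target (3β-silyloxy-polypoda-8(26),13,17,21-tetraene)
Conditions: Pd(OAc)2 (5 mol%), n-Bu3P (20 mol%), HCO2H, Et3N, THF, 60 °C
Reagents that add atoms: none
Why: Palladium-catalysed formate hydrogenolysis of an allylic carbonate, in which zerovalent palladium ionises the tertiary carbonate to a π-allyl complex and the palladium formate delivers hydride to the more substituted terminus C9 from the less hindered α face (opposite the axial C10 methyl), which should give the exocyclic C8=C26 alkene, the 9α hydrogen and the equatorial side chain.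

Step 12
Reactants: 22 tert-butyldimethylsilyl ether of the target
Product: 23 target CNP0192094.1
Conditions: Bu4NF (TBAF), THF, 50 °C
Reagents that add atoms: none
Why: Fluoride-induced cleavage of the hindered silyl ether frees the 3β-hydroxyl without acid, so the exocyclic and trisubstituted alkenes should be neither isomerised nor cyclised.

**Compound list**

1 | 2-methylcyclohex-2-en-1-one | CC1=CCCCC1=O | starting material
2 | (S)-2-methylcyclohex-2-en-1-ol | O[C@H]1CCCC=C1C | intermediate
3 | 1-iodo-2-methylprop-1-ene | CC(C)=CI | starting material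
4 | (S)-1-methyl-6-[(2-methylprop-1-en-1-yl)oxy]cyclohex-1-ene (allyl vinyl ether) | CC(C)=CO[C@H]1CCCC=C1C | intermediate (not isolated)
5 | (R)-2-methyl-2-(2-methylcyclohex-2-en-1-yl)propanal | O=CC(C)(C)[C@@H]1CCCC=C1C | intermediate
6 | 2-methyl-2-[(1S,2S,6R)-1-methyl-7-oxabicyclo[4.1.0]heptan-2-yl]propanal | O=CC(C)(C)[C@@H]1CCC[C@H]2O[C@@]12C | intermediate
7 | phenyl vinyl sulfone | C=CS(=O)(=O)c1ccccc1 | starting material
8 | C10 tertiary radical with C9 O–TiCp2Cl (ring-opened epoxide) | O=CC(C)(C)[C@@H]1CCC[C@@H](O[Ti](Cl)(C2C=CC=C2)C2C=CC=C2)[C]1C | intermediate (not isolated)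
9 | C2 sulfonyl radical (Giese adduct, C1–C10 bond formed) | O=CC(C)(C)[C@@H]1CCC[C@@H](O[Ti](Cl)(C2C=CC=C2)C2C=CC=C2)[C@@]1(C)C[CH]S(=O)(=O)c1ccccc1 | intermediate (not isolated)
10 | 2α-phenylsulfonyl-4,4,10-trimethyl-trans-decalin-3β,9α-diol (5α-H, 10β-CH3) | O[C@@H]1CCC[C@H]2C(C)(C)[C@@H](O)[C@H](S(=O)(=O)c3ccccc3)C[C@]12C | intermediate
11 | 4,4,10-trimethyl-trans-decalin-3β,9α-diol | O[C@@H]1CCC[C@H]2C(C)(C)[C@@H](O)CC[C@]12C | intermediate
12 | 3β-(tert-butyldimethylsilyloxy)-4,4,10-trimethyl-trans-decalin-9α-ol | O[C@@H]1CCC[C@H]2C(C)(C)[C@@H](O[Si](C)(C)C(C)(C)C)CC[C@]12C | intermediate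
13 | 3β-(tert-butyldimethylsilyloxy)-4,4,10-trimethyl-trans-decalin-9-one | O=C1CCC[C@H]2C(C)(C)[C@@H](O[Si](C)(C)C(C)(C)C)CC[C@]12C | intermediate
14 | 3β-(tert-butyldimethylsilyloxy)-4,4,10-trimethyl-8-methylene-trans-decalin-9-one | C=C1CC[C@H]2C(C)(C)[C@@H](O[Si](C)(C)C(C)(C)C)CC[C@]2(C)C1=O | intermediate
15 | thioanisole | CSc1ccccc1 | starting material
16 | (2E,6E)-farnesyl bromide | BrC/C=C(\C)CC/C=C(\C)CCC=C(C)C | starting material
17 | (phenylthio)methyllithium | [Li]CSc1ccccc1 | intermediate (not isolated)
18 | (3E,7E)-4,8,12-trimethyltrideca-3,7,11-trien-1-yl phenyl sulfide (homofarnesyl phenyl sulfide) | c1ccccc1SCC/C=C(\C)CC/C=C(\C)CCC=C(C)C | intermediate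
19 | (3E,7E)-homofarnesyllithium | [Li]CC/C=C(\C)CC/C=C(\C)CCC=C(C)C | intermediate (not isolated)
20 | C9 lithium alkoxide (9β-O, 9α-homofarnesyl, 8-methylene, 3β-silyloxy) | [Li]O[C@@]1(CC/C=C(\C)CC/C=C(\C)CCC=C(C)C)C(=C)CC[C@H]2C(C)(C)[C@@H](O[Si](C)(C)C(C)(C)C)CC[C@]12C | intermediate (not isolated)
21 | 3β-(tert-butyldimethylsilyloxy)-9α-homofarnesyl-4,4,10-trimethyl-8-methylene-trans-decalin-9β-yl methyl carbonate | COC(=O)O[C@@]1(CC/C=C(\C)CC/C=C(\C)CCC=C(C)C)C(=C)CC[C@H]2C(C)(C)[C@@H](O[Si](C)(C)C(C)(C)C)CC[C@]12C | intermediate
22 | tert-butyldimethylsilyl ether of the target | C=C1CC[C@H]2C(C)(C)[C@@H](O[Si](C)(C)C(C)(C)C)CC[C@]2(C)[C@H]1CC/C=C(\C)CC/C=C(\C)CCC=C(C)C | intermediate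
23 | CNP0192094.1, (2S,4aR,5S,8aR)-1,1,4a-trimethyl-6-methylidene-5-[(3E,7E)-4,8,12-trimethyltrideca-3,7,11-trien-1-yl]decahydronaphthalen-2-ol | C=C1CC[C@H]2C(C)(C)[C@@H](O)CC[C@]2(C)[C@H]1CC/C=C(\C)CC/C=C(\C)CCC=C(C)C | target

**Count**

Total steps: 12. Longest linear sequence: 11 (steps 1–8 and 10–12; step 9 prepares the side-chain reagent).

**Steps most likely to fail**

Step 4 (labelled step). The tertiary C10 radical may be captured by Cp2TiCl and lost by β-hydride elimination or reduction before it reaches the sulfone, or the titanated sulfone may be protonated before it closes onto the aldehyde. The fallback keeps a one-flask formation of both bonds but uses a known anionic Michael-initiated ring closure with Robinson-type regiochemistry. It sets out from aldehyde 5. Hydroboration–oxidation (BH3·THF; NaOH, H2O2) reduces the aldehyde and hydrates the alkene anti-Markovnikov on the face opposite the arm to give the hydroboration diol F1. Dess–Martin oxidation of both carbinols gives the keto aldehyde F2. KOtBu in THF/tert-butanol equilibrates to the more substituted C10 enolate, which adds to phenyl vinyl sulfone 7 anti to the C5 arm; the sulfonyl carbanion formed in the Michael step closes onto the aldehyde to give the keto hydroxy sulfone F3, with hydroxyl and sulfonyl equatorial through the reversible aldol. Silylation (TBSCl, imidazole) gives the silyl ether F4, and buffered sodium amalgam at −20 °C removes the sulfonyl group and returns to ketone 13; any C9 carbinol from over-reduction would be re-oxidised as in step 7.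

Step 2. The copper-mediated C–O coupling of the hindered secondary allylic alcohol may stall, or the vinyl iodide may be consumed by elimination before the ether forms. The fallback sets out from alcohol 2. Acylation with isobutyryl chloride (pyridine, DMAP) gives the isobutyrate ester F5. An Ireland–Claisen rearrangement (LDA, TMSCl, THF, −78 °C to reflux; aqueous acid) gives the acid F6 with the same suprafacial chirality transfer. LiAlH4 reduction gives the alcohol F7, and Dess–Martin oxidation returns to aldehyde 5.

Step 11. Hydride may be delivered to the primary allyl terminus (giving the tetrasubstituted C8=C9 alkene) or to the β face of C9. The fallback sets out from alkoxide 20, which is quenched with water instead of the chloroformate to give the tertiary allylic alcohol F8. Rhenium-catalysed 1,3-transposition (Ph3SiOReO3, Et2O, rt) moves the hydroxyl to C26 and gives the primary allylic alcohol F9. A Mitsunobu reaction with 2-nitrobenzenesulfonylhydrazide (PPh3, DEAD, N-methylmorpholine, −30 °C to rt) gives, after loss of the sulfinic acid, the allylic diazene F10; its retro-ene loss of dinitrogen delivers hydrogen to C9 from the open α face and returns to silyl ether 22.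

**Further compounds**

F1 | step 4 | 2-[(1,2-cis-2,3-trans)-3-hydroxy-2-methylcyclohexyl]-2-methylpropan-1-ol (hydroboration diol) | OCC(C)(C)[C@@H]1CCC[C@@H](O)[C@@H]1C
F2 | step 4 | 2-methyl-2-(cis-2-methyl-3-oxocyclohexyl)propanal (keto aldehyde) | O=CC(C)(C)[C@@H]1CCCC(=O)[C@@H]1C
F3 | step 4 | 3β-hydroxy-2α-phenylsulfonyl-4,4,10-trimethyl-trans-decalin-9-one (keto hydroxy sulfone) | O=C1CCC[C@H]2C(C)(C)[C@@H](O)[C@H](S(=O)(=O)c3ccccc3)C[C@]12C
F4 | step 4 | 3β-(tert-butyldimethylsilyloxy)-2α-phenylsulfonyl-4,4,10-trimethyl-trans-decalin-9-one (silyl ether) | O=C1CCC[C@H]2C(C)(C)[C@@H](O[Si](C)(C)C(C)(C)C)[C@H](S(=O)(=O)c3ccccc3)C[C@]12C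
F5 | step 2 | (S)-2-methylcyclohex-2-en-1-yl 2-methylpropanoate (isobutyrate ester) | CC(C)C(=O)O[C@H]1CCCC=C1C
F6 | step 2 | (R)-2-methyl-2-(2-methylcyclohex-2-en-1-yl)propanoic acid | OC(=O)C(C)(C)[C@@H]1CCCC=C1C
F7 | step 2 | (R)-2-methyl-2-(2-methylcyclohex-2-en-1-yl)propan-1-ol | OCC(C)(C)[C@@H]1CCCC=C1C
F8 | step 11 | 3β-(tert-butyldimethylsilyloxy)-9α-homofarnesyl-4,4,10-trimethyl-8-methylene-trans-decalin-9β-ol (tertiary allylic alcohol) | O[C@@]1(CC/C=C(\C)CC/C=C(\C)CCC=C(C)C)C(=C)CC[C@H]2C(C)(C)[C@@H](O[Si](C)(C)C(C)(C)C)CC[C@]12C
F9 | step 11 | 3β-(tert-butyldimethylsilyloxy)-8-(hydroxymethyl)-9-homofarnesyl-4,4,10-trimethyl-trans-decal-8(9)-ene (primary allylic alcohol) | OCC1=C(CC/C=C(\C)CC/C=C(\C)CCC=C(C)C)[C@@]2(C)CC[C@H](O[Si](C)(C)C(C)(C)C)C(C)(C)[C@@H]2CC1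
F10 | step 11 | allylic diazene of F9 (C26–N=NH) | N=NCC1=C(CC/C=C(\C)CC/C=C(\C)CCC=C(C)C)[C@@]2(C)CC[C@H](O[Si](C)(C)C(C)(C)C)C(C)(C)[C@@H]2CC1
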